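## The problem

Atoms are numbered as they occur in the SMILES string of the target (C1 to O26). The compound is a tetracycle: a cyclohex-2-ene-1,4-dione (ring A: C7, C8, C10, C11, C12, C14), a cyclohexene (ring B: C7, C14, C15, C16, C17, C23), a cyclopentane (ring C: C16–C20) and a furan-3-one (ring D: C5, O6, C7, C23, C25). Rings B and C are trans-fused at C16–C17, rings B and D are cis-fused at C7–C23, and rings A and D meet only at C7. There are six stereocentres (5R, 7S, 16R, 17S, 20S, 23R), and C7 and C23 are adjacent and fully substituted. C17 can set C16 (trans), C16 can set C20, C17 can set C23 through the closure of ring B, and C23 fixes C7 because ring D can only close cis; C5 is remote from all of them and needs a reagent. The cross-conjugated enedione with its exocyclic C14=C15 bond, the tertiary C20 alcohol and the C5 hydrogen (allylic and next to the C25 ketone) will not survive strong acid or base, so ring A is best kept aromatic until the last step. Ring A is at the oxidation level of a 4-methoxyphenol that has been oxidised once at C7 and has lost an oxygen from C15. Ring C, with trans C16/C17 next to the methyl carbinol C20, is cyclopent-2-en-1-one in disguise (C20 carbonyl, C16 α, C17 β): C16 carries C15, a benzaldehyde carbon of ring A, C17 carries C23, an alkenyl carbon, and an aldol at C15 leaves exactly the oxygen that must later depart to give C14=C15.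

## Retrosynthesis

**Ring D and the enedione (24 from 22).** The O6–C7 bond is cut and ring A is returned to a 4-methoxyphenol carrying a C15 hydroxyl, which gives phenol 22. Oxidation of 22 at trivalent iodine should let the C5 hydroxyl close ring D at C7 (spiro dienone 23), and the enol ether at C12 should then expel the C15 hydroxyl and lose methanol. Closing ring D by O6–C5 bond formation instead would need a free tertiary alcohol on a dearomatised ring, which is harder to handle. The forward step has to beat attack of outside nucleophiles at C12; C7 must follow from C23.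

**Side chain (22 back to aldehyde 18).** Ketone 21 is 22 with three methoxymethyl ethers; its C25 carbonyl comes from alcohol 20, whose C4=C2 bond comes from cross-metathesis of vinyl compound 19. The C25–C5 bond of 19 is cut to aldehyde 18 and a γ-alkoxyallylborane, so that C5 arrives as a nucleophile already carrying its oxygen and its configuration. An acyl-anion equivalent at C25 adding to 3-methylbut-2-enal would be shorter but leaves C5 uncontrolled. The free ketol exists only in 22.

**Ring B (18 back to 15).** Aldehyde 18 comes from silyl ether 16 through alcohol 17. In 16 the C7–C23 bond is cut to aryl bromide 15, which carries a 1,1-disubstituted alkene. Acid-mediated closure through a C23 cation was weighed first: it would ionise the benzylic C15 ether, the cation lies next to an oxygen-bearing carbon, and a planar cation does not tell C24 from C25. A reductive Heck closure is non-acidic and its four-centre insertion geometry does distinguish the two carbons; the price is a bromine at C7.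

**C20 (15 back to 13).** The C20–C21 bond is cut to ketone 14, the methoxymethyl ether of aldol 13. Methyl addition must come anti to the C16 branch. The ether prevents retro-aldol cleavage and is later the leaving group at C15.

**Key disconnection (13 to 10, 9 and 3).** C17–C23 and C16–C15 are cut together, giving cyclopent-2-en-1-one 10, alkenylborane 9 and aldehyde 3. Fifteen of the 21 skeletal carbons and three stereocentres arrive in one operation, and the enolate is formed regiospecifically. A stepwise addition followed by deprotonation would not distinguish C16 from C19.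

**Fragments.** Aldehyde 3 comes from 1 by bromination (2) and protection. Borane 9 comes from 4 by silylation (5), lithiation and transfer to 6.

## Roads not taken

Alternative 1: The cut is C14=C15 and C7–C23, so that ring B is forged on a hydroxyquinone. 2-Hydroxy-1,4-benzoquinone A1 would condense through C14 with the aldehyde of keto aldehyde A2, and the C23 enol would add to the C7 carbonyl of the resulting tricarbonyl to give A3. Ring D would then close by allylic substitution of the carbonate at C5. Its merits are real: ring A is at the final oxidation level from the start, no protecting groups sit on it, and C5 is set late by the ring system. In that respect it is better than the chosen plan, which spends steps on protection and a dearomatisation. Its weak points are that alkylidene tricarbonyls of this kind are strong Michael acceptors at C15 and are usually captured there (by a second hydroxyquinone or by the enol), not at the C7 carbonyl. The C7/C23 pair of quaternary centres would come from a reversible aldol with no clear facial bias. A2 already contains C16, C17 and C20 and would itself need chemistry like the chosen key step. The chosen plan sets against it a C23 centre fixed by insertion geometry and no bond formation to a vicinal tricarbonyl.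

Alternative 2: The cut is C16–C20. Ozonolysis of the ring alkene of (S)-limonene A4 gives keto aldehyde A5, and an amine-catalysed aldol addition of C16 to the methyl ketone gives A6 with C16, C17 and C20 in place. This is shorter and cheaper for ring C than the chosen plan, needs no metal catalyst and takes C17 from the chiral pool; here it is clearly better. Against it: the β-hydroxy aldehyde loses water easily and C16 can epimerise. The isopropenyl group carries no oxygen at C25, so C24 and C25 would have to be told apart by an allylic oxidation that also threatens H17. Ring A would still have to be added to C15 afterwards. The chosen plan has C14–C15, the C25 oxygen and the C16/C17 relation in hand after one step.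

Alternative 3: The cut is C7–C14 and C17–C23, closing rings A and B at once. A Z-enedione, unmasked from a furan, links a furanone dienophile to a 1-vinylcyclopentene in precursor A7, and gentle heating would give adduct A8. It is the most convergent of the four plans and would form the C7/C23 pair suprafacially in one step; if it worked it would be shorter. Its weak points: the dienophile is a tetrasubstituted, oxygen-donor-substituted alkene that must form two adjacent quaternary centres, while the enedione alkene in the tether is the far better dienophile and invites dimerisation. The Z-enedione isomerises readily. A8 still has C15=C16, so C16 would be set by a late isomerisation, and the trans B/C fusion would not be assured. The chosen plan makes the same centres one at a time by steps with individual precedent.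

Key step: step 5

Remark: the sense of induction of (S)-BINAP in step 5 and of the (+)-α-pinene-derived boron reagent in step 11 is taken from the usual models; if either runs the other way on these substrates, the antipode is used and nothing else changes.

## Route

Step 1
Reactants: 1 5-hydroxy-2-methoxybenzaldehyde
Product: 2 2-bromo-3-hydroxy-6-methoxybenzaldehyde
Conditions: Br2, NaOAc, AcOH, rt
Reagents that add atoms: bromine, BrBr
Why: Electrophilic aromatic bromination directed by the free hydroxyl; of its two ortho sites the one flanked by the formyl group (C7) is expected to react, as with isovanillin and 3-hydroxybenzaldehyde, where the site para to the formyl group is left alone.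

Step 2
Reactants: 2 2-bromo-3-hydroxy-6-methoxybenzaldehyde
Product: 3 2-bromo-6-methoxy-3-(methoxymethoxy)benzaldehyde
Conditions: MOMCl, i-Pr2NEt, CH2Cl2, 0 °C to rt
Reagents that add atoms: chloromethyl methyl ether, COCCl
Why: O-Alkylation of the phenol (Williamson-type acetal formation); the small methoxymethyl ether fits beside the bromide and survives all basic and organometallic steps that follow.

Step 3
Reactants: 4 2-bromoprop-2-en-1-ol
Product: 5 (2-bromoprop-2-en-1-yloxy)triisopropylsilane
Conditions: i-Pr3SiCl, imidazole, DMF, rt
Reagents that add atoms: chlorotriisopropylsilane, CC(C)[Si](Cl)(C(C)C)C(C)C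
Why: Silylation of a primary alcohol; the triisopropylsilyl group resists oxygen-to-carbon silyl migration in the alkenyllithium at −78 °C and is a poor leaving group.

Step 4
Reactants: 5 (2-bromoprop-2-en-1-yloxy)triisopropylsilane; 6 9-methoxy-9-borabicyclo[3.3.1]nonane
Product: 9 9-[3-(triisopropylsilyloxy)prop-1-en-2-yl]-9-borabicyclo[3.3.1]nonane, via alkenyllithium 7 (not isolated), via lithium methoxyborate 8 (not isolated)
Conditions: t-BuLi (2.1 equiv), Et2O, −78 °C; 6, −78 °C; BF3·OEt2, −78 °C to rt; filtration, toluene
Reagents that add atoms: none
Why: Bromine–lithium exchange gives 7, which adds to the boron of 6 to form borate 8; BF3·OEt2 removes methoxide and leaves the neutral B-alkenyl borane, the standard route to B-substituted 9-borabicyclononanes.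

Step 5
Reactants: 10 cyclopent-2-en-1-one; 9 9-[3-(triisopropylsilyloxy)prop-1-en-2-yl]-9-borabicyclo[3.3.1]nonane; 3 2-bromo-6-methoxy-3-(methoxymethoxy)benzaldehyde
Product: 13 anti aldol (2S,3S)-2-[(R)-aryl(hydroxy)methyl]-3-alkenylcyclopentan-1-one (15R,16S,17S), via boron enolate 11 (not isolated), via boron aldolate 12 (not isolated)
Conditions: [Rh(OMe)(C8H12)]2 (1.5 mol %), (S)-BINAP (3.3 mol %), toluene, 80 °C; then 3, −78 to 0 °C; then H2O2, pH 7 buffer, MeOH, 0 °C
Reagents that add atoms: none
Why: The methoxo-rhodium–BINAP complex takes the alkenyl group from boron, the alkenylrhodium inserts 10 on the enone face left open by (S)-BINAP to give a rhodium enolate with C17 (S), and exchange with a second molecule of 9 releases boron enolate 11 and returns alkenylrhodium. Because 11 arises by conjugate addition and not by deprotonation, only the C16 enolate exists. Aldehyde 3 is then bound by boron and adds through a closed six-membered chair transition state on the enolate face away from the new C17 substituent, which makes C16 and C17 trans. The cyclic enolate has its ring carbon anti to oxygen and should give the anti (15R) carbinol, a centre that is erased later. No ring is closed. The closest known reactions are the rhodium–BINAP 1,4-addition of B-aryl-9-borabicyclononanes to cyclic enones with aldol capture of the boron enolate, and the asymmetric transfer of alkenyl groups from boron to cyclopent-2-en-1-one. The step needs enantioface control (ligand), trans selectivity (C17 substituent) and insertion that outruns loss of the allylic silyloxy group from the alkenylmetal; the bulky, weakly basic silyl ether is chosen for that reason, and the aryl bromide enters only after the rhodium-catalysed stage.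

Step 6
Reactants: 13 anti aldol
Product: 14 C15 methoxymethyl ether of 13
Conditions: MOMCl, i-Pr2NEt, n-Bu4NI (cat.), CH2Cl2, 0 °C to rt
Reagents that add atoms: chloromethyl methyl ether, COCCl
Why: Acetal formation at the secondary carbinol under weakly basic conditions; the ether blocks retro-aldol cleavage in step 7 and later serves as the leaving group at C15.

Step 7
Reactants: 14 C15 methoxymethyl ether of 13
Product: 15 tertiary alcohol (1S,2S,3S)-1-methylcyclopentan-1-ol (15R,16S,17S,20S)
Conditions: MeMgBr, CeCl3, THF, −78 °C
Reagents that add atoms: methylmagnesium bromide, C[Mg]Br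
Why: Organocerium 1,2-addition, non-basic so that C16 is not epimerised; the nucleophile should enter the C20 carbonyl anti to the large C16 branch, placing methyl trans and hydroxyl cis to C15 (20S).

Step 8
Reactants: 15 tertiary alcohol
Product: 16 ring A–B–C tricycle with C23 methyl and C25 silyloxymethyl (23R)
Conditions: Pd(OAc)2 (10 mol %), PPh3 (25 mol %), HCO2Na, n-Bu4NCl, DMF, 90 °C
Reagents that add atoms: none
Why: Reductive Heck cyclisation: zerovalent palladium inserts into C7–Br, 6-exo syn carbopalladation of the 1,1-disubstituted alkene forms C7–C23, and the neopentyl palladium, having no β-hydrogen, is reduced by formate to the C24 methyl. With ring C bonds equatorial in a chair-like ring B, the eclipsed four-centre insertion should place the palladium-bearing C24 pseudo-axial and anti to H17, so that C25 becomes the equatorial arm and C23 is R.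

Step 9
Reactants: 16 tricyclic silyl ether
Product: 17 primary alcohol at C25
Conditions: n-Bu4NF, THF, rt
Reagents that add atoms: none
Why: Fluoride cleavage of the silyl ether; the acetals, the tertiary alcohol and the aryl ethers are inert.

Step 10
Reactants: 17 primary alcohol
Product: 18 C25 aldehyde
Conditions: Dess–Martin periodinane, pyridine, CH2Cl2, 0 °C to rt
Reagents that add atoms: none
Why: Dess–Martin oxidation of the primary alcohol; the aldehyde has no α-hydrogen and the tertiary alcohol cannot be oxidised.

Step 11
Reactants: 18 C25 aldehyde
Product: 19 syn 1,2-diol mono(methoxymethyl) ether with a vinyl group on C5 (5R,25R)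
Conditions: (Z)-γ-(methoxymethoxy)allyl-B(Ipc)2 [from CH2=CHCH2OCH2OMe, s-BuLi, (−)-Ipc2BOMe, BF3·OEt2], THF, −78 °C; then NaOH, H2O2
Reagents that add atoms: (Z)-γ-(methoxymethoxy)allyldiisopinocampheylborane, COCO/C=C\CB([C@@H]1C[C@@H]2C[C@@H](C2(C)C)[C@H]1C)[C@@H]1C[C@@H]2C[C@@H](C2(C)C)[C@H]1C
Why: Brown alkoxyallylboration through a chair transition state (aldehyde substituent equatorial, Z-alkoxy group axial) gives the syn product; the isopinocampheyl groups set C5 as R, and the C25 configuration is irrelevant because C25 is oxidised in step 13.

Step 12
Reactants: 19 vinyl compound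
Product: 20 2-methylprop-1-enyl compound
Conditions: 2-methylbut-2-ene (excess), RuCl2(=CHPh)(PCy3)(H2IMes) (second-generation Grubbs catalyst, 5 mol %), CH2Cl2, 40 °C
Reagents that add atoms: 2-methylbut-2-ene, CC=C(C)C
Why: Olefin cross-metathesis turns the vinyl group into the 2-methylprop-1-enyl group; the substrate has no other alkene and C5 is untouched.

Step 13
Reactants: 20 secondary alcohol at C25
Product: 21 C25 ketone
Conditions: Dess–Martin periodinane, pyridine, CH2Cl2, 0 °C
Reagents that add atoms: none
Why: Dess–Martin oxidation of the hindered secondary alcohol under buffered conditions, so that the allylic C5–H is not enolised and the alkene stays out of conjugation.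

Step 14
Reactants: 21 C25 ketone
Product: 22 phenol with free C5, C15 and C20 hydroxyls
Conditions: Me2BBr, CH2Cl2, −78 °C; then aq. NaHCO3, THF
Reagents that add atoms: none
Why: Lewis-acid cleavage of the three acetal ethers at −78 °C (the borane attacks the methoxy oxygen, not the C–O bonds to C5, C8 or C15), then hydrolysis of the bromomethyl ethers; no protic acid touches the benzylic carbinol or the allylic ketol.

Step 15
Reactants: 22 phenol
Product: 24 the target CNP0156201.1, via spiro dienone 23 (not isolated)
Conditions: PhI(OAc)2, (CF3)2CHOH, −20 °C; then H2O, TsOH (cat.), THF, 0 °C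
Reagents that add atoms: water, O
Why: Oxidative dearomatisation of a 4-methoxyphenol at trivalent iodine: the O-methyl quinone oxocarbenium ion is captured at C7 by the C5 hydroxyl in a 5-exo spiro closure on the face where C25 stands, so C7 is S. Acid then ionises the C15 hydroxyl through the C12 enol ether (Stork–Danheiser-type hydrolysis), water adds at C12 and methanol leaves, giving C12=O and C14=C15.

## Compound list

1 | 5-hydroxy-2-methoxybenzaldehyde | COc1ccc(O)cc1C=O | starting material
2 | 2-bromo-3-hydroxy-6-methoxybenzaldehyde | COc1ccc(O)c(Br)c1C=O | intermediate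
3 | 2-bromo-6-methoxy-3-(methoxymethoxy)benzaldehyde | COCOc1ccc(OC)c(C=O)c1Br | intermediate
4 | 2-bromoprop-2-en-1-ol | C=C(Br)CO | starting material
5 | (2-bromoprop-2-en-1-yloxy)triisopropylsilane | C=C(Br)CO[Si](C(C)C)(C(C)C)C(C)C | intermediate
6 | 9-methoxy-9-borabicyclo[3.3.1]nonane | COB1C2CCCC1CCC2 | starting material
7 | 2-lithio-3-(triisopropylsilyloxy)prop-1-ene | [Li]C(=C)CO[Si](C(C)C)(C(C)C)C(C)C | intermediate
8 | lithium 9-methoxy-9-[3-(triisopropylsilyloxy)prop-1-en-2-yl]-9-boratabicyclo[3.3.1]nonane | [Li+].C=C(CO[Si](C(C)C)(C(C)C)C(C)C)[B-]1(OC)C2CCCC1CCC2 | intermediate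
9 | 9-[3-(triisopropylsilyloxy)prop-1-en-2-yl]-9-borabicyclo[3.3.1]nonane | C=C(CO[Si](C(C)C)(C(C)C)C(C)C)B1C2CCCC1CCC2 | intermediate
10 | cyclopent-2-en-1-one | O=C1C=CCC1 | starting material
11 | 9-borabicyclononyl enolate (C16=C20) of (3S)-3-[3-(triisopropylsilyloxy)prop-1-en-2-yl]cyclopentanone | C=C(CO[Si](C(C)C)(C(C)C)C(C)C)[C@H]1CCC(OB2C3CCCC2CCC3)=C1 | intermediate
12 | O-(9-borabicyclononyl) aldolate of 13 (15R,16S,17S) | O=C1CC[C@H](C(=C)CO[Si](C(C)C)(C(C)C)C(C)C)[C@H]1[C@@H](OB1C2CCCC1CCC2)c1c(Br)c(OCOC)ccc1OC | intermediate
13 | (2S,3S)-2-[(R)-[2-bromo-6-methoxy-3-(methoxymethoxy)phenyl](hydroxy)methyl]-3-[3-(triisopropylsilyloxy)prop-1-en-2-yl]cyclopentan-1-one | O=C1CC[C@H](C(=C)CO[Si](C(C)C)(C(C)C)C(C)C)[C@H]1[C@@H](O)c1c(Br)c(OCOC)ccc1OC | intermediate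
14 | (2S,3S)-2-[(R)-[2-bromo-6-methoxy-3-(methoxymethoxy)phenyl](methoxymethoxy)methyl]-3-[3-(triisopropylsilyloxy)prop-1-en-2-yl]cyclopentan-1-one | O=C1CC[C@H](C(=C)CO[Si](C(C)C)(C(C)C)C(C)C)[C@H]1[C@@H](OCOC)c1c(Br)c(OCOC)ccc1OC | intermediate
15 | (1S,2S,3S)-2-[(R)-[2-bromo-6-methoxy-3-(methoxymethoxy)phenyl](methoxymethoxy)methyl]-1-methyl-3-[3-(triisopropylsilyloxy)prop-1-en-2-yl]cyclopentan-1-ol | COCOc1ccc(OC)c(c1Br)[C@H](OCOC)[C@@H]1[C@H](CC[C@]1(C)O)C(=C)CO[Si](C(C)C)(C(C)C)C(C)C | intermediate
16 | linear benzo-fused tricycle (hexahydro-1H-cyclopenta[b]naphthalene; rings A, B, C) with C8 OMOM, C12 OMe, C15 OMOM, C20 (OH)(Me), C23 (Me)(CH2OSi(i-Pr)3); 15R,16S,17S,20S,23R | COCOc1ccc(OC)c2c1[C@](C)(CO[Si](C(C)C)(C(C)C)C(C)C)[C@H]1CC[C@](C)(O)[C@@H]1[C@H]2OCOC | intermediate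
17 | as 16 with C23 (Me)(CH2OH) | COCOc1ccc(OC)c2c1[C@](C)(CO)[C@H]1CC[C@](C)(O)[C@@H]1[C@H]2OCOC | intermediate
18 | as 16 with C23 (Me)(CHO) | COCOc1ccc(OC)c2c1[C@](C)(C=O)[C@H]1CC[C@](C)(O)[C@@H]1[C@H]2OCOC | intermediate
19 | as 16 with C23 (Me)[(25R)-CH(OH)–(5R)-CH(OMOM)–CH=CH2] | COCOc1ccc(OC)c2c1[C@](C)([C@@H](O)[C@H](OCOC)C=C)[C@H]1CC[C@](C)(O)[C@@H]1[C@H]2OCOC | intermediate
20 | as 19 with CH=C(CH3)2 in place of CH=CH2 | COCOc1ccc(OC)c2c1[C@](C)([C@@H](O)[C@H](OCOC)C=C(C)C)[C@H]1CC[C@](C)(O)[C@@H]1[C@H]2OCOC | intermediate
21 | as 20 with C25 ketone: C23 (Me)[C(=O)–(5R)-CH(OMOM)–CH=C(CH3)2] | COCOc1ccc(OC)c2c1[C@](C)(C(=O)[C@H](OCOC)C=C(C)C)[C@H]1CC[C@](C)(O)[C@@H]1[C@H]2OCOC | intermediate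
22 | 4-methoxyphenol tricycle with free C8 OH, C15 OH, C20 OH and C23 (Me)[C(=O)–(5R)-CH(OH)–CH=C(CH3)2]; 5R,15R,16S,17S,20S,23R | Oc1ccc(OC)c2c1[C@](C)(C(=O)[C@H](O)C=C(C)C)[C@H]1CC[C@](C)(O)[C@@H]1[C@H]2O | intermediate
23 | spiro dienone: ring D closed (O6–C7), C8 ketone, C10=C11, C12(OMe)=C14 enol ether, C15 OH; 5R,7S,15R,16S,17S,20S,23R | CC(C)=C[C@H]1O[C@@]23C(=O)C=CC(OC)=C2[C@H](O)[C@@H]2[C@H](CC[C@]2(C)O)[C@@]3(C)C1=O | intermediate
24 | CNP0156201.1 (5R,7S,16R,17S,20S,23R) | CC(C)=C[C@H]1O[C@@]23C(=O)C=CC(=O)C2=C[C@@H]2[C@H](CC[C@]2(C)O)[C@@]3(C)C1=O | target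

## Step count and risks

Total: 15 steps. Longest linear sequence: 13 steps (steps 1, 2 and 5–15; the branch through steps 3 and 4 is equally long).

**Step 5 (key step).** The most likely failure is loss of the allylic silyloxy group by β-elimination from the alkenylrhodium (or alkenylborane) before the enone inserts, which would give an allene and stop turnover. A second risk is slow aldol capture of the doubly ortho-substituted aldehyde, which would leave the enolate to be protonated. Fallback: alkenyllithium 7 (from 5) is transmetalated with ZnCl2 to alkenylzinc chloride F1 and added to 10 with [RhCl((S)-BINAP)]2, i.e. [RhCl(C44H32P2)]2, and Me3SiCl in THF at 20 °C, which gives the regiodefined silyl enol ether F2. A Mukaiyama aldol of F2 with 3 (BF3·OEt2, CH2Cl2, −78 °C) then returns to the route at 13. The open transition state may also give the C15 epimer F3, which would be separated; it is not lost in principle, since C15 becomes sp2 at the end.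

**Step 8.** Insertion into the hindered alkene may be slower than formate reduction of the arylpalladium bromide, so that the bromide is simply replaced by hydrogen. Peri strain between the C15 ether and the C12 methoxyl could also push the insertion through a boat-like arrangement and erode the C23 selectivity. Fallback: from 15, bromine–magnesium exchange (i-PrMgCl·LiCl) and protonation give the bromine-free arene F4. A hydrogen-atom-transfer hydroarylation (Co(salen), i.e. N,N′-bis(salicylidene)ethylenediaminocobalt, Co(C16H14N2O2); N-fluoro-2,4,6-trimethylpyridinium triflate; PhSiH3) then joins C7 to C23 under non-acidic conditions and returns at 16. C23 would rest on substrate bias alone in that case and the epimers would have to be separated.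

**Step 15.** The oxidised ring may be captured at C12 by acetate or traces of water faster than the hindered C7 is reached by the C5 hydroxyl, which amounts to oxidative demethylation. Fallback: this path is taken on purpose. From 22, PhI(OAc)2 in aqueous MeCN gives the p-quinone F5. Camphorsulfonic acid (cat.) in CH2Cl2 should then bring about conjugate addition of the C5 hydroxyl to C7 and loss of water from C15 through the C12 enol, returning at 24.

**Step 14.** The Lewis acid may ionise the benzylic C15–O bond of the electron-rich arene, followed by loss of H16 or capture by bromide. Fallback: the order is reversed so that no aromatic ring is present when the acetals are cleaved. From 21, (NH4)2Ce(NO3)6 in MeCN–H2O at 0 °C oxidises the ring to the bis(methoxymethyl) quinone F6. Me2BBr at −78 °C then frees the hydroxyls to give F5, which closes to 24 as in the fallback for step 15.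

**Step 1.** Bromination may go to C10 (ortho to the hydroxyl, para to the formyl group) or twice. Fallback: from 1, MOMCl and i-Pr2NEt give 2-methoxy-5-(methoxymethoxy)benzaldehyde F7. In one flask the formyl group is masked as its lithium α-amino alkoxide (LiN(Me)CH2CH2NMe2), n-BuLi metalates the position between the two directing groups, and BrCCl2CCl2Br delivers the bromine, returning at 3.

## Further compounds

F1 | step 5 | [3-(triisopropylsilyloxy)prop-1-en-2-yl]zinc chloride | Cl[Zn]C(=C)CO[Si](C(C)C)(C(C)C)C(C)C
F2 | step 5 | trimethylsilyl enol ether (C16=C20) of (3S)-3-[3-(triisopropylsilyloxy)prop-1-en-2-yl]cyclopentanone | C=C(CO[Si](C(C)C)(C(C)C)C(C)C)[C@H]1CCC(O[Si](C)(C)C)=C1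
F3 | step 5 | (15S) epimer of aldol 13 | O=C1CC[C@H](C(=C)CO[Si](C(C)C)(C(C)C)C(C)C)[C@H]1[C@H](O)c1c(Br)c(OCOC)ccc1OC
F4 | step 8 | bromine-free analogue of 15 | COCOc1ccc(OC)c(c1)[C@H](OCOC)[C@@H]1[C@H](CC[C@]1(C)O)C(=C)CO[Si](C(C)C)(C(C)C)C(C)C
F5 | step 15 | p-quinone with free C5, C15 and C20 hydroxyls and C25 ketone | O=C1C=CC(=O)C2=C1[C@](C)(C(=O)[C@H](O)C=C(C)C)[C@H]1CC[C@](C)(O)[C@@H]1[C@H]2O
F6 | step 14 | p-quinone with C5 and C15 methoxymethyl ethers | O=C1C=CC(=O)C2=C1[C@](C)(C(=O)[C@H](OCOC)C=C(C)C)[C@H]1CC[C@](C)(O)[C@@H]1[C@H]2OCOC
F7 | step 1 | 2-methoxy-5-(methoxymethoxy)benzaldehyde | COCOc1ccc(OC)c(C=O)c1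
A1 | alternative 1 | 2-hydroxy-1,4-benzoquinone | O=C1C=CC(=O)C(O)=C1
A2 | alternative 1 | cyclopentane keto aldehyde with C20 silyl ether and C25 enone carbonate (C23 epimers) | O=C[C@@H]1[C@H](CC[C@]1(C)O[Si](C)(C)C(C)(C)C)C(C)C(=O)/C=C/C(C)(C)OC(=O)OC
A3 | alternative 1 | tricyclic enedione with free C7 hydroxyl and C25 enone carbonate | O[C@@]12C(=O)C=CC(=O)C1=C[C@@H]1[C@H](CC[C@]1(C)O[Si](C)(C)C(C)(C)C)[C@@]2(C)C(=O)/C=C/C(C)(C)OC(=O)OC
A4 | alternative 2 | (S)-limonene | CC1=CC[C@H](CC1)C(C)=C
A5 | alternative 2 | (3S)-6-oxo-3-(prop-1-en-2-yl)heptanal | O=CC[C@H](CCC(C)=O)C(C)=C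
A6 | alternative 2 | 2-formyl-1-methyl-3-(prop-1-en-2-yl)cyclopentan-1-ol | O=C[C@@H]1[C@H](CC[C@]1(C)O)C(C)=C
A7 | alternative 3 | Z-enedione-linked furanone and 1-vinylcyclopentene | CC(C)=C[C@H]1OC(C(=O)/C=C\C(=O)/C=C/C2=CCC[C@]2(C)O[Si](C)(C)C(C)(C)C)=C(C)C1=O
A8 | alternative 3 | tetracyclic Diels–Alder adduct with C15=C16 | CC(C)=C[C@H]1O[C@@]23C(=O)C=CC(=O)[C@@H]2C=C2[C@H](CC[C@]2(C)O[Si](C)(C)C(C)(C)C)[C@@]3(C)C1=O
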